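**Retrosynthetic overview**
- The palmitate is put on last, at the C7 CH2OH freed from its silyl ether. The C2'–C3' bond of the enone comes from a Liebeskind–Srogl coupling of a thioester with 2-methylprop-1-enylboronic acid.
- The strategy rests on chroman C2: a quaternary carbon bearing O1, a methyl group and the C1'H2–C2'(=O) arm. This is the imprint of a phenol oxygen, a 1,1-disubstituted alkene and one CO, so O1–C2 and C1'–C2' are cut together.
- That cut opens the dihydropyran ring to a 3-(3-methylbut-3-enyl)salicylaldehyde, cyclised by an enantioselective Pd(II) oxypalladation/methoxycarbonylation.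
- The salicylaldehyde comes from a symmetrical 4-alkyl-3,5-dimethoxybenzyl silyl ether by mono-demethylation and then phenol-directed ortho-formylation. The alkyl chain is attached by Negishi coupling.
- Ring order: the benzene ring is bought; the dihydropyran ring (O1–C2–C3–C4–C4a–C8a) is the only ring formed, in step 7.

Key step: step 7

Assumption: the (S,S)-Bn-BOXAX ligand (made separately by the established route, not counted) is taken to give the (2S) chroman, as in simpler 2-methylchroman-2-ylacetates; if the sense proved opposite, the (R,R) ligand would be used with no other change.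

**Route**

Step 1
Reactants: 1 4-bromo-2-methylbut-1-ene
Product: 2 (3-methylbut-3-en-1-yl)zinc bromide, used as a titrated THF solution
Conditions: Zn dust (activated with 1,2-dibromoethane and TMSCl, cat.), LiCl, THF, 50 °C
Reagents that add atoms: zinc, [Zn]
Why: Direct insertion of LiCl-activated zinc into a primary C–Br bond (Knochel-type organozinc formation); the isolated alkene is inert and the homoallylic zinc reagent should not rearrange.

Step 2
Reactants: 3 methyl 4-bromo-3,5-dimethoxybenzoate; 2 (3-methylbut-3-en-1-yl)zinc bromide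
Product: 4 methyl 3,5-dimethoxy-4-(3-methylbut-3-en-1-yl)benzoate
Conditions: Pd(OAc)2 (2 mol %), SPhos (4 mol %), THF, rt → 50 °C
Reagents that add atoms: none
Why: Negishi sp3–sp2 coupling, in which the para ester speeds oxidative addition at the di-ortho-methoxy bromide, SPhos suits hindered partners and lets reductive elimination outrun β-hydride elimination, and the alkylzinc leaves the ester alone.

Step 3
Reactants: 4 methyl 3,5-dimethoxy-4-(3-methylbut-3-en-1-yl)benzoate
Product: 5 [3,5-dimethoxy-4-(3-methylbut-3-en-1-yl)phenyl]methanol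
Conditions: LiAlH4, THF, 0 °C; Fieser work-up
Reagents that add atoms: none
Why: Hydride reduction of a benzoate ester to the benzylic alcohol; the aryl ethers and the unactivated alkene are inert to LiAlH4.

Step 4
Reactants: 5 [3,5-dimethoxy-4-(3-methylbut-3-en-1-yl)phenyl]methanol
Product: 6 tert-butyl{[3,5-dimethoxy-4-(3-methylbut-3-en-1-yl)phenyl]methoxy}dimethylsilane
Conditions: TBSCl, imidazole, CH2Cl2, 0 °C → rt
Reagents that add atoms: tert-butyldimethylsilyl chloride, CC(C)(C)[Si](C)(C)Cl
Why: Imidazole-promoted silylation of a primary alcohol, giving an ether that is stable to the basic and Pd-mediated steps that follow.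

Step 5
Reactants: 6 tert-butyl{[3,5-dimethoxy-4-(3-methylbut-3-en-1-yl)phenyl]methoxy}dimethylsilane
Product: 7 5-{[(tert-butyldimethylsilyl)oxy]methyl}-3-methoxy-2-(3-methylbut-3-en-1-yl)phenol
Conditions: NaSEt (3–4 equiv), DMF, 120 °C, Ar; cold dilute HCl to pH 6
Reagents that add atoms: none
Why: Nucleophilic O-demethylation of an aryl methyl ether by thiolate (SN2 at methyl); the two methoxy groups are equivalent by symmetry, the phenoxide formed deactivates the second one so the mono-phenol should result, and the soft thiolate should spare the alkyl silyl ether and the alkene.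

Step 6
Reactants: 7 5-{[(tert-butyldimethylsilyl)oxy]methyl}-3-methoxy-2-(3-methylbut-3-en-1-yl)phenol
Product: 8 6-{[(tert-butyldimethylsilyl)oxy]methyl}-2-hydroxy-4-methoxy-3-(3-methylbut-3-en-1-yl)benzaldehyde
Conditions: anhydrous MgCl2 (2 equiv), Et3N (4 equiv), paraformaldehyde (6 equiv), THF, reflux
Reagents that add atoms: paraformaldehyde (as formaldehyde), C=O
Why: Casnati–Skattebøl magnesium-mediated ortho-formylation, in which the magnesium phenoxide delivers formaldehyde to the only free ortho carbon and a second formaldehyde oxidises the resulting benzylic alkoxide by hydride transfer; the acid-free conditions spare the alkene and the silyl ether.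

Step 7
Reactants: 8 6-{[(tert-butyldimethylsilyl)oxy]methyl}-2-hydroxy-4-methoxy-3-(3-methylbut-3-en-1-yl)benzaldehyde
Product: 9 methyl 2-[(2S)-7-{[(tert-butyldimethylsilyl)oxy]methyl}-8-formyl-5-methoxy-2-methyl-3,4-dihydro-2H-chromen-2-yl]acetate
Conditions: Pd(TFA)2 (5 mol %), (S,S)-Bn-BOXAX (20 mol %), p-benzoquinone (4 equiv), CO (1 atm), MeOH, rt (to 40 °C if slow)
Reagents that add atoms: carbon monoxide, [C-]#[O+]; methanol, CO
Why: The BOXAX-bound Pd(II) trifluoroacetate binds the 1,1-disubstituted alkene and the phenol oxygen adds to its internal carbon (O1–C2), leaving a primary alkyl–Pd next to a quaternary carbon; with no β-hydrogen it inserts CO and the acyl–Pd is cleaved by methanol (C1'–C2'), benzoquinone returning Pd(0) to Pd(II). The closest known reaction type is the enantioselective domino Wacker oxypalladation/alkoxycarbonylation of 2-(3-methylbut-3-enyl)phenols to methyl 2-methylchroman-2-ylacetates. The dihydropyran ring closes in the 6-exo-trig mode. The C2 stereocentre is set in the oxypalladation, where the bisoxazoline on the axially chiral binaphthyl backbone differentiates the two alkene faces, the (S,S) ligand being used for the (2S) product. The step needs enantiofacial selectivity, which rests on the ligand alone, and 6-exo over 7-endo regiochemistry, which the two-carbon tether and Markovnikov addition secure; there is a single free OH, and the formyl and silyl ether groups are spectators. Because the phenol is hydrogen-bonded to the ortho formyl group the addition is expected to be slower than for electron-rich phenols, hence the high ligand-to-palladium ratio to suppress an unligated racemic pathway.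

Step 8
Reactants: 9 methyl 2-[(2S)-7-{[(tert-butyldimethylsilyl)oxy]methyl}-8-formyl-5-methoxy-2-methyl-3,4-dihydro-2H-chromen-2-yl]acetate
Product: 10 2-[(2S)-7-{[(tert-butyldimethylsilyl)oxy]methyl}-8-formyl-5-methoxy-2-methyl-3,4-dihydro-2H-chromen-2-yl]acetic acid
Conditions: LiOH·H2O, THF/MeOH/H2O, rt; cold 0.5 M HCl to pH 4
Reagents that add atoms: lithium hydroxide (its oxygen becomes the carboxyl OH), [Li+].[OH-]
Why: Saponification of an unhindered methyl ester; the aldehyde has no α-hydrogen, the primary silyl ether tolerates LiOH at rt, and the quaternary C2 cannot epimerise.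

Step 9
Reactants: 10 2-[(2S)-7-{[(tert-butyldimethylsilyl)oxy]methyl}-8-formyl-5-methoxy-2-methyl-3,4-dihydro-2H-chromen-2-yl]acetic acid
Product: 11 S-phenyl 2-[(2S)-7-{[(tert-butyldimethylsilyl)oxy]methyl}-8-formyl-5-methoxy-2-methyl-3,4-dihydro-2H-chromen-2-yl]ethanethioate
Conditions: PhSH, DCC, DMAP (cat.), CH2Cl2, 0 °C → rt
Reagents that add atoms: thiophenol, Sc1ccccc1
Why: Steglich-type thioesterification through the O-acylisourea; the near-neutral conditions preserve the aldehyde and silyl ether, and an S-aryl thioester is chosen because it undergoes C–S oxidative addition readily in the next step.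

Step 10
Reactants: 11 S-phenyl 2-[(2S)-7-{[(tert-butyldimethylsilyl)oxy]methyl}-8-formyl-5-methoxy-2-methyl-3,4-dihydro-2H-chromen-2-yl]ethanethioate; 12 (2-methylprop-1-en-1-yl)boronic acid
Product: 13 (2S)-7-{[(tert-butyldimethylsilyl)oxy]methyl}-5-methoxy-2-methyl-2-(4-methyl-2-oxopent-3-en-1-yl)-3,4-dihydro-2H-chromene-8-carbaldehyde
Conditions: Pd2(dba)3 (2.5 mol %), tri(2-furyl)phosphine (15 mol %), copper(I) thiophene-2-carboxylate (1.6 equiv), THF, 50 °C, Ar
Reagents that add atoms: none
Why: Liebeskind–Srogl coupling, in which Pd(0) inserts into the acyl C–S bond, the Cu(I) carboxylate activates sulfur and boron for base-free transmetalation, and reductive elimination forms C2'–C3'; the neutral conditions tolerate the aldehyde and should avoid β-elimination of the aryloxy group.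

Step 11
Reactants: 13 (2S)-7-{[(tert-butyldimethylsilyl)oxy]methyl}-5-methoxy-2-methyl-2-(4-methyl-2-oxopent-3-en-1-yl)-3,4-dihydro-2H-chromene-8-carbaldehyde
Product: 14 (2S)-7-(hydroxymethyl)-5-methoxy-2-methyl-2-(4-methyl-2-oxopent-3-en-1-yl)-3,4-dihydro-2H-chromene-8-carbaldehyde
Conditions: HF·pyridine, pyridine, THF, 0 °C → rt
Reagents that add atoms: none
Why: Fluoride-mediated desilylation under buffered, weakly acidic conditions; basic fluoride is avoided so that the β-aryloxy ketone does not open by retro-oxa-Michael reaction, which would racemise C2.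

Step 12
Reactants: 14 (2S)-7-(hydroxymethyl)-5-methoxy-2-methyl-2-(4-methyl-2-oxopent-3-en-1-yl)-3,4-dihydro-2H-chromene-8-carbaldehyde; 15 hexadecanoyl chloride
Product: 16 [(2S)-8-formyl-5-methoxy-2-methyl-2-(4-methyl-2-oxopent-3-en-1-yl)-3,4-dihydro-2H-chromen-7-yl]methyl hexadecanoate
Conditions: pyridine, CH2Cl2, 0 °C
Reagents that add atoms: none
Why: O-acylation of a primary benzylic alcohol with an acid chloride; the ortho and para oxygen substituents deactivate the aldehyde, so the open hydroxy-aldehyde rather than the lactol should be the reacting form, and the weak base leaves the β-aryloxy enone and C2 untouched.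

**Compound list**
1 | 4-bromo-2-methylbut-1-ene | C=C(C)CCBr | starting material
2 | (3-methylbut-3-en-1-yl)zinc bromide | C=C(C)CC[Zn]Br | intermediate
3 | methyl 4-bromo-3,5-dimethoxybenzoate | COC(=O)c1cc(OC)c(Br)c(OC)c1 | starting material
4 | methyl 3,5-dimethoxy-4-(3-methylbut-3-en-1-yl)benzoate | COC(=O)c1cc(OC)c(CCC(C)=C)c(OC)c1 | intermediate
5 | [3,5-dimethoxy-4-(3-methylbut-3-en-1-yl)phenyl]methanol | OCc1cc(OC)c(CCC(C)=C)c(OC)c1 | intermediate
6 | tert-butyl{[3,5-dimethoxy-4-(3-methylbut-3-en-1-yl)phenyl]methoxy}dimethylsilane | CC(C)(C)[Si](C)(C)OCc1cc(OC)c(CCC(C)=C)c(OC)c1 | intermediate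
7 | 5-{[(tert-butyldimethylsilyl)oxy]methyl}-3-methoxy-2-(3-methylbut-3-en-1-yl)phenol | CC(C)(C)[Si](C)(C)OCc1cc(O)c(CCC(C)=C)c(OC)c1 | intermediate
8 | 6-{[(tert-butyldimethylsilyl)oxy]methyl}-2-hydroxy-4-methoxy-3-(3-methylbut-3-en-1-yl)benzaldehyde | C=C(C)CCc1c(O)c(C=O)c(CO[Si](C)(C)C(C)(C)C)cc1OC | intermediate
9 | methyl 2-[(2S)-7-{[(tert-butyldimethylsilyl)oxy]methyl}-8-formyl-5-methoxy-2-methyl-3,4-dihydro-2H-chromen-2-yl]acetate | CC(C)(C)[Si](C)(C)OCc1cc(OC)c2c(c1C=O)O[C@](C)(CC(=O)OC)CC2 | intermediate
10 | 2-[(2S)-7-{[(tert-butyldimethylsilyl)oxy]methyl}-8-formyl-5-methoxy-2-methyl-3,4-dihydro-2H-chromen-2-yl]acetic acid | CC(C)(C)[Si](C)(C)OCc1cc(OC)c2c(c1C=O)O[C@](C)(CC(=O)O)CC2 | intermediate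
11 | S-phenyl 2-[(2S)-7-{[(tert-butyldimethylsilyl)oxy]methyl}-8-formyl-5-methoxy-2-methyl-3,4-dihydro-2H-chromen-2-yl]ethanethioate | CC(C)(C)[Si](C)(C)OCc1cc(OC)c2c(c1C=O)O[C@](C)(CC(=O)Sc3ccccc3)CC2 | intermediate
12 | (2-methylprop-1-en-1-yl)boronic acid | CC(C)=CB(O)O | starting material
13 | (2S)-7-{[(tert-butyldimethylsilyl)oxy]methyl}-5-methoxy-2-methyl-2-(4-methyl-2-oxopent-3-en-1-yl)-3,4-dihydro-2H-chromene-8-carbaldehyde | CC(C)(C)[Si](C)(C)OCc1cc(OC)c2c(c1C=O)O[C@](C)(CC(=O)C=C(C)C)CC2 | intermediate
14 | (2S)-7-(hydroxymethyl)-5-methoxy-2-methyl-2-(4-methyl-2-oxopent-3-en-1-yl)-3,4-dihydro-2H-chromene-8-carbaldehyde | OCc1cc(OC)c2c(c1C=O)O[C@](C)(CC(=O)C=C(C)C)CC2 | intermediate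
15 | hexadecanoyl chloride | CCCCCCCCCCCCCCCC(=O)Cl | starting material
16 | [(2S)-8-formyl-5-methoxy-2-methyl-2-(4-methyl-2-oxopent-3-en-1-yl)-3,4-dihydro-2H-chromen-7-yl]methyl hexadecanoate | CCCCCCCCCCCCCCCC(=O)OCc1cc(OC)c2c(c1C=O)O[C@](C)(CC(=O)C=C(C)C)CC2 | target

**Summary**
Total step count: 12.
Longest linear sequence: 12 steps (1 → 2 → 4 → 5 → 6 → 7 → 8 → 9 → 10 → 11 → 13 → 14 → 16); 11 steps counted from aryl bromide 3.

**Steps most likely to fail**

Step 7. The hydrogen-bonded, electron-poor phenol may add slowly and may chelate palladium together with the formyl oxygen. The reaction could then stall, or an unligated pathway could take over and erode enantiofacial selectivity. Fallback, with the stereocentre secured by resolution instead of by the catalyst: setting out from 8, the oxypalladation/methoxycarbonylation would be run without chiral ligand under the more electrophilic unligated Pd(TFA)2 (p-benzoquinone, CO, MeOH, rt to 40 °C). This should give racemic methyl 2-[7-{[(tert-butyldimethylsilyl)oxy]methyl}-8-formyl-5-methoxy-2-methyl-3,4-dihydro-2H-chromen-2-yl]acetate F1. Preparative chromatography on a chiral stationary phase would separate F1 into 9 and its antipode, methyl 2-[(2R)-7-{[(tert-butyldimethylsilyl)oxy]methyl}-8-formyl-5-methoxy-2-methyl-3,4-dihydro-2H-chromen-2-yl]acetate F2, which is set aside. The route is rejoined at 9.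

Step 10. The β,β-disubstituted alkenylboronic acid may protodeboronate or transmetalate sluggishly, so the thioester could be left unconsumed or lose the aryloxy group by β-elimination on long heating. Fallback, an acyl chloride/organostannane ketone synthesis: setting out from 10, 1-chloro-N,N,2-trimethylprop-1-en-1-amine (CH2Cl2, 0 °C) would give under neutral conditions 2-[(2S)-7-{[(tert-butyldimethylsilyl)oxy]methyl}-8-formyl-5-methoxy-2-methyl-3,4-dihydro-2H-chromen-2-yl]acetyl chloride F3. Stille acylation of F3 with commercial tributyl(2-methylprop-1-en-1-yl)stannane (Pd(PPh3)4 cat., toluene, 60 °C) should then give enone 13, where the route is rejoined.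

Step 5. At 120 °C the silyl ether may be lost, or a second demethylation may begin before the first is complete. Fallback, with the order of operations changed so that no silyl ether is exposed to thiolate: setting out from 5, NaSEt in DMF at 120 °C would give 5-(hydroxymethyl)-3-methoxy-2-(3-methylbut-3-en-1-yl)phenol F4. Both hydroxyl groups would be silylated (TBSCl, imidazole, DMF) to tert-butyl{[3-{[tert-butyl(dimethyl)silyl]oxy}-5-methoxy-4-(3-methylbut-3-en-1-yl)phenyl]methoxy}dimethylsilane F5. The aryl silyl ether alone would then be cleaved with K2CO3 in MeOH at rt, returning to the route at 7.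

**Further compounds**
F1 | step 7 | racemic methyl 2-[7-{[(tert-butyldimethylsilyl)oxy]methyl}-8-formyl-5-methoxy-2-methyl-3,4-dihydro-2H-chromen-2-yl]acetate | CC(C)(C)[Si](C)(C)OCc1cc(OC)c2c(c1C=O)OC(C)(CC(=O)OC)CC2
F2 | step 7 | methyl 2-[(2R)-7-{[(tert-butyldimethylsilyl)oxy]methyl}-8-formyl-5-methoxy-2-methyl-3,4-dihydro-2H-chromen-2-yl]acetate | CC(C)(C)[Si](C)(C)OCc1cc(OC)c2c(c1C=O)O[C@@](C)(CC(=O)OC)CC2
F3 | step 10 | 2-[(2S)-7-{[(tert-butyldimethylsilyl)oxy]methyl}-8-formyl-5-methoxy-2-methyl-3,4-dihydro-2H-chromen-2-yl]acetyl chloride | CC(C)(C)[Si](C)(C)OCc1cc(OC)c2c(c1C=O)O[C@](C)(CC(=O)Cl)CC2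
F4 | step 5 | 5-(hydroxymethyl)-3-methoxy-2-(3-methylbut-3-en-1-yl)phenol | OCc1cc(O)c(CCC(C)=C)c(OC)c1
F5 | step 5 | tert-butyl{[3-{[tert-butyl(dimethyl)silyl]oxy}-5-methoxy-4-(3-methylbut-3-en-1-yl)phenyl]methoxy}dimethylsilane | CC(C)(C)[Si](C)(C)OCc1cc(O[Si](C)(C)C(C)(C)C)c(CCC(C)=C)c(OC)c1
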